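**Plan**

1. Numbering used here: core ring C1 (oxirane carbon carrying the side chain), C2 (CHOH), C3 (=CH), C4 (=C–CH2OH, the CH2 is C7), C5 (CHOH), C6 (oxirane CH); side chain C1'(OH)–C2'H=C3'(Me)–C4'H=C5'H; cyclohexane C1''–C6''.
2. Retrosynthetic cuts, in order: the silyl ethers; C1'–C2' (alkenyllithium + epoxy aldehyde); the oxirane C1–O–C6 (from a C1=C6 enal); ring bonds C1–C2 and C5–C6 together ([4+2]); C4'=C5' (Horner–Wadsworth–Emmons); C1''–C2'' (epoxy-olefin cyclisation).
3. Feature used: in ring C1–C6 the only alkene C3=C4 lies between the carbinol carbons C2 and C5, whose oxygens are cis, and C1 carries the carbonyl-level carbon C1'. This is a cis-1,4-dioxygenated cyclohexene that a 1,4-dioxygenated diene (C2=C3–C4=C5) and an alkynoyl unit (C6≡C1–C1'=O) assemble in one event; tying O5 to the C7 oxygen in a dioxasiline ring fixes the diene geometry.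
4. Forward: dihydroxyacetone → cyclic silyl dienol ether diene; copper-catalysed cycloaddition with a propioloyl pyrazole builds ring C1–C6 (C5–C6 leads, C1–C2 closes the ring); acyl pyrazole → enal → epoxy aldehyde; separately geranyl acetate → cyclohexane aldehyde → (1Z,3E)-dienyl iodide; union at C1'–C2'; global desilylation.
5. Stereochemistry: C2/C5 cis from the suprafacial cycloaddition, absolute sense from the chiral copper catalyst; oxirane anti to both silyloxy groups (substrate control); C1' by Felkin–Anh/Cornforth addition; C3'' from Shi epoxidation, C1''/C6'' from the chair cyclisation; C2'=C3' Z from anti carbomagnesiation, C4'=C5' E from the olefination.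

Key step: step 6

Assumption (remark on the chemistry): the L-configured amino amide ligand is taken to deliver 10 to the diene face that leads to 11; if the sense of induction is the opposite one, the D-configured ligand is used in its place.

**Route**

Step 1
Reactants: 1 1,3-dihydroxyacetone dimer
Product: 3 2,2-di-tert-butyl-1,3,2-dioxasilinan-5-one, via dihydroxyacetone monomer 2 (not isolated)
Conditions: t-Bu2Si(OTf)2, pyridine, DMF, 0 °C to rt
Reagents that add atoms: di-tert-butylsilyl bis(trifluoromethanesulfonate), CC(C)(C)[Si](OS(=O)(=O)C(F)(F)F)(OS(=O)(=O)C(F)(F)F)C(C)(C)C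
Why: Silylene protection of a 1,3-diol: the dimer opens to the monomer in DMF and the bis-triflate bridges its two primary hydroxyls to the six-membered silylene ketone.

Step 2
Reactants: 3 2,2-di-tert-butyl-1,3,2-dioxasilinan-5-one + 4 diethyl (cyanomethyl)phosphonate
Product: 5 2-(2,2-di-tert-butyl-1,3,2-dioxasilinan-5-ylidene)acetonitrile
Conditions: NaH, THF, 0 °C; then 3, 0 °C to rt
Reagents that add atoms: none
Why: Horner–Wadsworth–Emmons olefination of an activated α,α'-dioxygenated ketone, which is symmetric so that no alkene geometry arises.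

Step 3
Reactants: 5 2-(2,2-di-tert-butyl-1,3,2-dioxasilinan-5-ylidene)acetonitrile
Product: 6 2-(2,2-di-tert-butyl-1,3,2-dioxasilinan-5-ylidene)acetaldehyde
Conditions: i-Bu2AlH (1.1 equiv), CH2Cl2, −78 °C; aq. potassium sodium tartrate
Reagents that add atoms: water, O
Why: Partial reduction of the conjugated nitrile to the aluminium aldimine and its hydrolysis to the enal (nitrile-to-aldehyde reduction).

Step 4
Reactants: 6 2-(2,2-di-tert-butyl-1,3,2-dioxasilinan-5-ylidene)acetaldehyde
Product: 7 tert-butyl{[(E)-2-(2,2-di-tert-butyl-4H-1,3,2-dioxasilin-5-yl)ethenyl]oxy}dimethylsilane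
Conditions: TBSOTf, Et3N, Et2O, 0 °C; used without chromatography
Reagents that add atoms: tert-butyldimethylsilyl trifluoromethanesulfonate, CC(C)(C)[Si](C)(C)OS(=O)(=O)C(F)(F)F
Why: Silyl dienol ether formation by γ-deprotonation of the O-silylated enal: both γ-CH2 groups give the same diene, the ring holds the new enol ether oxygen cis to the remaining CH2O arm, and the s-trans enal gives the E silyl enol ether.

Step 5
Reactants: 8 propiolic acid + 9 3,5-dimethyl-1H-pyrazole
Product: 10 1-(3,5-dimethyl-1H-pyrazol-1-yl)prop-2-yn-1-one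
Conditions: DCC, CH2Cl2, 0 °C to rt
Reagents that add atoms: none
Why: Carbodiimide-mediated N-acylation of the pyrazole gives an activated amide that can bind a metal through N2 and the carbonyl oxygen.

Step 6
Reactants: 7 tert-butyl{[(E)-2-(2,2-di-tert-butyl-4H-1,3,2-dioxasilin-5-yl)ethenyl]oxy}dimethylsilane + 10 1-(3,5-dimethyl-1H-pyrazol-1-yl)prop-2-yn-1-one
Product: 11 (3,5-dimethyl-1H-pyrazol-1-yl)[(6S,8aS)-2,2-di-tert-butyl-6-(tert-butyldimethylsilyloxy)-6,8a-dihydro-4H-1,3,2-benzodioxasilin-7-yl]methanone (the two ring oxygens cis)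
Conditions: 7 (1.2 equiv), Cu(OTf)2 (10 mol%), (S)-2-amino-N-cyclopentyl-3-(naphthalen-2-yl)propanamide (11 mol%), 4 Å molecular sieves, MeCN, −40 °C
Reagents that add atoms: none
Why: Copper-catalysed enantioselective Diels–Alder reaction of an alkynoyl pyrazole, closest in type to the divalent-copper amino-amide catalysed [4+2] cycloadditions of 1-alkynoyl-3,5-dimethylpyrazoles with dienes and the Mukaiyama–Michael additions of silyl enol ethers to the same acceptors: Cu binds pyrazole N2 and the carbonyl oxygen, which lowers the alkyne LUMO and shields one face. The cycloaddition is strongly asynchronous: C5 of 7 is the more nucleophilic terminus because the charge it leaves is shared by the fully substituted C4 and the silyloxy-bearing C2, so it bonds first to the unsubstituted alkyne carbon C6, and the copper allenolate carbon C1 then closes the ring onto C2. The cyclohexa-1,4-diene ring is closed suprafacially on the diene in a [4π+2π] mode (at the stepwise limit a 6-(enolexo)-exo-trig closure of the allenolate on the silyloxocarbenium ion). C2 and C5 come out cis because both oxygens sit on the outside of the s-cis diene, O5 held there by the dioxasiline ring and O2 by the E enol ether, and their absolute configuration is set by the catalyst through the open face of the chelated dienophile and the placement of the diene body away from the ligand. No endo or exo stereocentre arises because C1 and C6 stay sp2. The step needs bonding of C5 (not C2) to C6, which the C4 substituent secures; ring closure faster than silyl transfer to the enolate, which the bulky silyl groups and low temperature favour; and the absence of protic acid, so that the adduct does not lose silanol to an arene.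

Step 7
Reactants: 11 acyl pyrazole cycloadduct
Product: 12 (6S,8aS)-2,2-di-tert-butyl-6-(tert-butyldimethylsilyloxy)-6,8a-dihydro-4H-1,3,2-benzodioxasilin-7-carbaldehyde
Conditions: i-Bu2AlH (1.05 equiv), CH2Cl2, −78 °C; aq. potassium sodium tartrate
Reagents that add atoms: none
Why: Partial reduction of an activated amide: the N-acyl pyrazole gives a chelated tetrahedral aluminate that collapses to the enal only on work-up.

Step 8
Reactants: 12 core enal
Product: 13 epoxy aldehyde (12 with an oxirane across C1–C6 on the face opposite both silyloxy groups; C1, C2, C5 and C6 arranged in space as in 30)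
Conditions: t-BuOOH (in decane), DBU, CH2Cl2, −20 to 0 °C
Reagents that add atoms: tert-butyl hydroperoxide, CC(C)(C)OO
Why: Weitz–Scheffer nucleophilic epoxidation of the enal: the peroxide adds to C6 and closes on C1 from the face anti to the C5 and C2 silyloxy groups, which sets C1 and C6, while the unactivated C3=C4 alkene is left alone.

Step 9
Reactants: 14 geranyl acetate
Product: 15 (2E)-5-[(2R)-3,3-dimethyloxiran-2-yl]-3-methylpent-2-en-1-yl acetate
Conditions: D-fructose-derived Shi ketone (30 mol%), KHSO5 (as 2KHSO5·KHSO4·K2SO4), K2CO3, Bu4NHSO4, MeCN/CH2(OMe)2/aq. Na2B4O7 buffer, 0 °C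
Reagents that add atoms: potassium peroxymonosulfate, [K+].[O-]S(=O)(=O)OO
Why: Shi epoxidation: the chiral dioxirane attacks the electron-richer 6,7-alkene (the 2,3-alkene is deactivated by the allylic acetate) through the spiro transition state that should give the R oxirane.

Step 10
Reactants: 15 (R)-6,7-epoxygeranyl acetate
Product: 17 [(1S,3R,6R)-3,6-dihydroxy-2,2,6-trimethylcyclohexyl]methyl acetate, via dioxanylium ion 16 (not isolated)
Conditions: SnCl4 (1.1 equiv), CH2Cl2, −78 °C; then aq. NaHCO3
Reagents that add atoms: water, O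
Why: Lewis acid-promoted epoxy-olefin (cation-olefin) cyclisation through a chair transition state in which the E alkene opens the oxirane at its tertiary carbon, the acetate carbonyl oxygen traps the tertiary cation anti to the new C–C bond and water opens the dioxanylium ion on work-up, so that C3'' keeps the oxirane configuration and C1'' and C6'' follow from the alkene geometry and the anti addition.

Step 11
Reactants: 17 diol acetate
Product: 18 [(1S,3R,6R)-2,2,6-trimethyl-3,6-bis(triethylsilyloxy)cyclohexyl]methyl acetate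
Conditions: TESOTf (2.5 equiv), 2,6-lutidine, CH2Cl2, −78 to 0 °C
Reagents that add atoms: triethylsilyl trifluoromethanesulfonate, CC[Si](CC)(CC)OS(=O)(=O)C(F)(F)F
Why: Silyl triflate silylation protects both the secondary and the hindered tertiary hydroxyl as fluoride-labile ethers.

Step 12
Reactants: 18 bis-TES acetate
Product: 19 [(1S,3R,6R)-2,2,6-trimethyl-3,6-bis(triethylsilyloxy)cyclohexyl]methanol
Conditions: i-Bu2AlH (2.2 equiv), CH2Cl2, −78 °C; aq. potassium sodium tartrate
Reagents that add atoms: none
Why: Reductive cleavage of the acetate frees the primary alcohol without touching the silyl ethers.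

Step 13
Reactants: 19 primary alcohol
Product: 20 (1R,3R,6R)-2,2,6-trimethyl-3,6-bis(triethylsilyloxy)cyclohexane-1-carbaldehyde
Conditions: Dess–Martin periodinane, NaHCO3, CH2Cl2, 0 °C to rt
Reagents that add atoms: none
Why: Dess–Martin oxidation under buffered, non-basic conditions gives the aldehyde without epimerisation at C1'' or loss of the β-silyloxy group.

Step 14
Reactants: 21 propargyl alcohol
Product: 23 (2Z)-3-iodo-2-methylprop-2-en-1-ol, via alkenylmagnesium alkoxide 22 (not isolated)
Conditions: MeMgBr (3 equiv), copper iodide CuI (10 mol%), THF, −10 °C to rt; then I2, −78 to 0 °C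
Reagents that add atoms: methylmagnesium bromide, C[Mg]Br; iodine, II
Why: Copper-catalysed anti carbomagnesiation of the propargylic alkoxide puts methyl on C2 and magnesium on C3 cis to the CH2O group in a five-membered chelate, which iodine cleaves with retention to the Z iodide.

Step 15
Reactants: 23 (2Z)-3-iodo-2-methylprop-2-en-1-ol
Product: 24 (1Z)-3-bromo-1-iodo-2-methylprop-1-ene
Conditions: CBr4, PPh3, CH2Cl2, 0 °C
Reagents that add atoms: carbon tetrabromide, BrC(Br)(Br)Br
Why: Appel bromination of the primary allylic alcohol proceeds by SN2 at carbon and leaves the vinyl iodide and its geometry untouched.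

Step 16
Reactants: 24 (1Z)-3-bromo-1-iodo-2-methylprop-1-ene + 25 triethyl phosphite
Product: 26 diethyl [(2Z)-3-iodo-2-methylprop-2-en-1-yl]phosphonate
Conditions: neat P(OEt)3, 90 °C
Reagents that add atoms: none
Why: Michaelis–Arbuzov reaction at the primary allylic bromide, the vinyl iodide being inert to the phosphite without a transition metal.

Step 17
Reactants: 20 cyclohexane carbaldehyde + 26 iodoallyl phosphonate
Product: 27 (1Z,3E)-1-iodo-2-methyl-4-[(1R,3R,6R)-2,2,6-trimethyl-3,6-bis(triethylsilyloxy)cyclohexyl]buta-1,3-diene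
Conditions: 26, LiN(SiMe3)2, THF, −78 °C; then 20, −78 to 0 °C
Reagents that add atoms: none
Why: Horner–Wadsworth–Emmons olefination with the allylic phosphonate anion should give the E C4'=C5' bond, the Z iodoalkene geometry of the reagent being kept at low temperature.

Step 18
Reactants: 27 dienyl iodide + 13 epoxy aldehyde
Product: 29 tetrasilyl-protected target (30 carrying a TBS ether on O2; a di-tert-butylsilylene across O5 and O7; TES ethers on the C3'' and C6'' oxygens; C1' hydroxyl free and S), via dienyllithium 28 (not isolated)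
Conditions: 27 (1.3 equiv), t-BuLi (2 equiv per 27), Et2O, −78 °C; then 13 in THF, −78 °C; aq. NH4Cl
Reagents that add atoms: none
Why: Iodine–lithium exchange with retention of the Z geometry and 1,2-addition of the alkenyllithium to the α,β-epoxy aldehyde under non-chelating Felkin–Anh/Cornforth control (carbonyl anti to the oxirane C–O bond, attack on the side away from C6) should give the anti epoxy alcohol, which is the 1'S configuration.

Step 19
Reactants: 29 tetrasilyl-protected target
Product: 30 target
Conditions: HF·pyridine, excess pyridine, THF, 0 °C to rt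
Reagents that add atoms: none
Why: Fluoride-mediated global desilylation removes the TBS and TES ethers and the silylene in one operation, the pyridine buffer avoiding both base-induced epoxide migration (Payne) and acid ionisation at the dienylic C1' carbinol.

**Compound list**

1 | 1,3-dihydroxyacetone dimer (2,5-bis(hydroxymethyl)-1,4-dioxane-2,5-diol) | OCC1(O)COC(O)(CO)CO1 | starting material
2 | 1,3-dihydroxyacetone (monomer) | OCC(=O)CO | intermediate (not isolated)
3 | 2,2-di-tert-butyl-1,3,2-dioxasilinan-5-one | O=C1CO[Si](C(C)(C)C)(C(C)(C)C)OC1 | intermediate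
4 | diethyl (cyanomethyl)phosphonate | N#CCP(=O)(OCC)OCC | starting material
5 | 2-(2,2-di-tert-butyl-1,3,2-dioxasilinan-5-ylidene)acetonitrile | N#CC=C1CO[Si](C(C)(C)C)(C(C)(C)C)OC1 | intermediate
6 | 2-(2,2-di-tert-butyl-1,3,2-dioxasilinan-5-ylidene)acetaldehyde | O=CC=C1CO[Si](C(C)(C)C)(C(C)(C)C)OC1 | intermediate
7 | tert-butyl{[(E)-2-(2,2-di-tert-butyl-4H-1,3,2-dioxasilin-5-yl)ethenyl]oxy}dimethylsilane | CC(C)(C)[Si](C)(C)O/C=C/C1=CO[Si](C(C)(C)C)(C(C)(C)C)OC1 | intermediate
8 | propiolic acid | C#CC(=O)O | starting material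
9 | 3,5-dimethyl-1H-pyrazole | Cc1cc(C)[nH]n1 | starting material
10 | 1-(3,5-dimethyl-1H-pyrazol-1-yl)prop-2-yn-1-one | C#CC(=O)n1nc(C)cc1C | intermediate
11 | (3,5-dimethyl-1H-pyrazol-1-yl)[(6S,8aS)-2,2-di-tert-butyl-6-(tert-butyldimethylsilyloxy)-6,8a-dihydro-4H-1,3,2-benzodioxasilin-7-yl]methanone | O=C(n1nc(C)cc1C)C1=C[C@H](O[Si](C(C)(C)C)(C(C)(C)C)OC2)C2=C[C@@H]1O[Si](C)(C)C(C)(C)C | intermediate
12 | (6S,8aS)-2,2-di-tert-butyl-6-(tert-butyldimethylsilyloxy)-6,8a-dihydro-4H-1,3,2-benzodioxasilin-7-carbaldehyde | O=CC1=C[C@H](O[Si](C(C)(C)C)(C(C)(C)C)OC2)C2=C[C@@H]1O[Si](C)(C)C(C)(C)C | intermediate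
13 | epoxy aldehyde: C1–C6 oxirane of 12, anti to both silyloxy groups | O=C[C@]12O[C@H]1[C@H](O[Si](C(C)(C)C)(C(C)(C)C)OC3)C3=C[C@@H]2O[Si](C)(C)C(C)(C)C | intermediate
14 | geranyl acetate | CC(=O)OC/C=C(\C)CCC=C(C)C | starting material
15 | (2E)-5-[(2R)-3,3-dimethyloxiran-2-yl]-3-methylpent-2-en-1-yl acetate | CC(=O)OC/C=C(\C)CC[C@H]1OC1(C)C | intermediate
16 | trans-fused 2-methyl-1,3-dioxan-2-ylium ion bridging the C6'' oxygen and the CH2O group (drawn with free C3'' hydroxyl) | C[C+]1OC[C@@H]2C(C)(C)[C@H](O)CC[C@@]2(C)O1 | intermediate (not isolated)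
17 | [(1S,3R,6R)-3,6-dihydroxy-2,2,6-trimethylcyclohexyl]methyl acetate | CC(=O)OC[C@@H]1C(C)(C)[C@H](O)CC[C@@]1(C)O | intermediate
18 | [(1S,3R,6R)-2,2,6-trimethyl-3,6-bis(triethylsilyloxy)cyclohexyl]methyl acetate | CC(=O)OC[C@@H]1C(C)(C)[C@H](O[Si](CC)(CC)CC)CC[C@@]1(C)O[Si](CC)(CC)CC | intermediate
19 | [(1S,3R,6R)-2,2,6-trimethyl-3,6-bis(triethylsilyloxy)cyclohexyl]methanol | OC[C@@H]1C(C)(C)[C@H](O[Si](CC)(CC)CC)CC[C@@]1(C)O[Si](CC)(CC)CC | intermediate
20 | (1R,3R,6R)-2,2,6-trimethyl-3,6-bis(triethylsilyloxy)cyclohexane-1-carbaldehyde | O=C[C@@H]1C(C)(C)[C@H](O[Si](CC)(CC)CC)CC[C@@]1(C)O[Si](CC)(CC)CC | intermediate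
21 | propargyl alcohol | C#CCO | starting material
22 | chelated (Z)-alkenylmagnesium alkoxide (4-methyl-2,5-dihydro-1,2-oxamagnesole) | CC1=C[Mg]OC1 | intermediate (not isolated)
23 | (2Z)-3-iodo-2-methylprop-2-en-1-ol | OC/C(C)=C\I | intermediate
24 | (1Z)-3-bromo-1-iodo-2-methylprop-1-ene | BrC/C(C)=C\I | intermediate
25 | triethyl phosphite | CCOP(OCC)OCC | starting material
26 | diethyl [(2Z)-3-iodo-2-methylprop-2-en-1-yl]phosphonate | CCOP(=O)(OCC)C/C(C)=C\I | intermediate
27 | (1Z,3E)-1-iodo-2-methyl-4-[(1R,3R,6R)-2,2,6-trimethyl-3,6-bis(triethylsilyloxy)cyclohexyl]buta-1,3-diene | CC(=C/I)/C=C/[C@@H]1C(C)(C)[C@H](O[Si](CC)(CC)CC)CC[C@@]1(C)O[Si](CC)(CC)CC | intermediate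
28 | (1Z,3E)-dienyllithium from 27 (Li in place of I) | CC(=C/[Li])/C=C/[C@@H]1C(C)(C)[C@H](O[Si](CC)(CC)CC)CC[C@@]1(C)O[Si](CC)(CC)CC | intermediate (not isolated)
29 | tetrasilyl-protected target (O2 TBS; O5/O7 di-tert-butylsilylene; C3'' and C6'' TES ethers; free 1'S hydroxyl) | CC(=C/[C@H](O)[C@]12O[C@H]1[C@H](O[Si](C(C)(C)C)(C(C)(C)C)OC3)C3=C[C@@H]2O[Si](C)(C)C(C)(C)C)/C=C/[C@@H]1C(C)(C)[C@H](O[Si](CC)(CC)CC)CC[C@@]1(C)O[Si](CC)(CC)CC | intermediate
30 | target | CC(=C/[C@H](O)[C@]12O[C@H]1[C@H](O)C(CO)=C[C@@H]2O)/C=C/[C@@H]1C(C)(C)[C@H](O)CC[C@@]1(C)O | target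

**Count and risks**

Total step count: 19. Longest linear sequence: 9 steps (steps 1, 2, 3, 4, 6, 7, 8, 18, 19).

Steps most likely to fail:

1. Step 6. The catalyst may discriminate poorly between the two diene faces, C2 instead of C5 may bond to C6, the silyl group may transfer to the enolate before ring closure, or the adduct may lose silanol and aromatise under the Lewis acid. Fallback, setting out from 7 and 10: the cycloaddition is run thermally without any catalyst (toluene, rt to 40 °C), which removes the Lewis acid and should give 11 together with the enantiomeric acyl pyrazole F1. The racemate is taken through steps 7 and 8 unchanged, giving 12 with the enantiomeric enal F2 and 13 with the enantiomeric epoxy aldehyde F3. In step 18 the enantiopure dienyllithium 28 turns the pair into 29 and the core-diastereomeric coupling product F4, which are separated by chromatography; the route is rejoined at 29.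

2. Step 10. The tertiary cation may lose a proton to cyclogeranyl alkenes or be captured by the oxirane-derived oxygen as a bicyclic ether instead of being trapped by the acetate. Fallback, setting out from 15: radical cyclisation with Cp2TiCl (trivalent titanium, from Cp2TiCl2 and Mn, THF) should give the exocyclic alkene F5. Epoxidation with mCPBA should occur from the equatorial direction, the axial face being blocked by the axial methyl on C2'', to give the spiro-epoxide F6. LiAlH4 opens the oxirane at its CH2 and cleaves the acetate to the triol F7, and selective acetylation of the primary hydroxyl (AcCl, 2,4,6-collidine, CH2Cl2, −78 °C) rejoins the route at 17.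

3. Step 18. Facial selectivity at the aldehyde may be poor if lithium chelation competes with the Cornforth arrangement. Fallback, setting out from the crude coupling product (29 mixed with the 1'-epimeric alcohol F8): the mixture is oxidised with Dess–Martin periodinane to the epoxy dienone F9, which is reduced at once with Zn(BH4)2 in Et2O at −20 °C. Chelation of zinc between the carbonyl and oxirane oxygens and hydride delivery on the side away from C6 should give 29, where the route is rejoined.

Further compounds

F1 | step 6 | enantiomeric acyl pyrazole (ent-11) | O=C(n1nc(C)cc1C)C1=C[C@@H](O[Si](C(C)(C)C)(C(C)(C)C)OC2)C2=C[C@H]1O[Si](C)(C)C(C)(C)C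
F2 | step 6 | enantiomeric enal (ent-12) | O=CC1=C[C@@H](O[Si](C(C)(C)C)(C(C)(C)C)OC2)C2=C[C@H]1O[Si](C)(C)C(C)(C)C
F3 | step 6 | enantiomeric epoxy aldehyde (ent-13) | O=C[C@@]12O[C@@H]1[C@@H](O[Si](C(C)(C)C)(C(C)(C)C)OC3)C3=C[C@H]2O[Si](C)(C)C(C)(C)C
F4 | step 6 | core-diastereomeric coupling product (29 with C1', C1, C2, C5 and C6 all inverted) | CC(=C/[C@@H](O)[C@@]12O[C@@H]1[C@@H](O[Si](C(C)(C)C)(C(C)(C)C)OC3)C3=C[C@H]2O[Si](C)(C)C(C)(C)C)/C=C/[C@@H]1C(C)(C)[C@H](O[Si](CC)(CC)CC)CC[C@@]1(C)O[Si](CC)(CC)CC
F5 | step 10 | exocyclic alkene, [(1S,3R)-3-hydroxy-2,2-dimethyl-6-methylidenecyclohexyl]methyl acetate | CC(=O)OC[C@@H]1C(C)(C)[C@H](O)CCC1=C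
F6 | step 10 | spiro-epoxide of F5 (oxirane oxygen equatorial, trans to the CH2OAc group) | CC(=O)OC[C@@H]1C(C)(C)[C@H](O)CC[C@]12CO2
F7 | step 10 | triol, 2-(hydroxymethyl)-1,3,3-trimethylcyclohexane-1,4-diol with the configuration of 17 | OC[C@@H]1C(C)(C)[C@H](O)CC[C@@]1(C)O
F8 | step 18 | 1'-epimeric alcohol (1'R epimer of 29) | CC(=C/[C@@H](O)[C@]12O[C@H]1[C@H](O[Si](C(C)(C)C)(C(C)(C)C)OC3)C3=C[C@@H]2O[Si](C)(C)C(C)(C)C)/C=C/[C@@H]1C(C)(C)[C@H](O[Si](CC)(CC)CC)CC[C@@]1(C)O[Si](CC)(CC)CC
F9 | step 18 | epoxy dienone (C1' ketone of 29) | CC(=C/C(=O)[C@]12O[C@H]1[C@H](O[Si](C(C)(C)C)(C(C)(C)C)OC3)C3=C[C@@H]2O[Si](C)(C)C(C)(C)C)/C=C/[C@@H]1C(C)(C)[C@H](O[Si](CC)(CC)CC)CC[C@@]1(C)O[Si](CC)(CC)CC
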